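Two questions stand, and one quantity serves both.

in all of them: left-handed substrate 0.50 M; right-handed substrate 0.50 M; precatalyst 0.50 mM

| charge | solid reagent | remark | time |
|---|---|---|---|
| north | 1.5 M | the very flask that is asked about, followed so far |  |
| south | 3 M | run made earlier |  |
| flask | 1.50 M |  | 40 h |

| run | time / h | right-handed substrate / % | left-handed substrate / % | left-handed product / % |
|---|---|---|---|---|
| north | 2.00 | 51 | 47 | 0 |
| north | 4.00 | 50 | 41 | 10 |
| north | 5.00 | 51 | 35 | 11 |
| north | 8.00 | 47 | 26 | 24 |
| south | 1.33 | 53 | 47 | 1 |
| south | 3.00 | 51 | 44 | 6 |
| south | 6.00 | 46 | 32 | 17 |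
| south | 15.0 | 43 | 12 | 40 |

(scatter of a reading: 1.5 percentage points)

- whether the excess of right-handed substrate over left-handed substrate among what is left of the two reaches 98% by 40 h (yes / no)
- the highest excess of right-handed substrate over left-handed substrate among what is left of the two up to 40 h

- catalyst is single-handed; left-handed substrate and right-handed substrate are mirror images of each other, charged as a racemate, each of them at the stated concentration
- solid reagent is a solid; its amount is given per volume of the solution
- at the start none of the solid reagent is in solution

1. The excess follows from the ratio of [right-handed substrate] to [left-handed substrate]. The substrates are the smaller charges, 0.50 M each against 1.50 M of solid reagent, but I assume no constant rate for either and follow their ratio directly. In north from 4.00 h to 8.00 h I read 0.0984 h⁻¹ for the sorting rate, the hourly rise of ln([right-handed substrate]/[left-handed substrate]). An excess of 98% needs that logarithm at 4.60.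

2. Solid charge: by hand, doubling it doubles the sorting rate if the charge counts. South, at 3 M, reads 0.101 h⁻¹ from 6.00 h to 15.0 h, about the same, so I see no gain from the larger charge.

3. Time: north stands at 0.592 at 8.00 h. A steady 0.0984 h⁻¹ arrives at 48.7 h, later than 40 h, with 95.4% by then. Arriving in time wants 0.125 h⁻¹.

4. But the rate may not stay steady: north read 0.0584 h⁻¹ from 2.00 h to 4.00 h, each point carrying 1.5 percentage points. The rise wanted, 1.27-fold, is smaller than the 1.68-fold read so far, but that reading lies within the scatter and does not show a further rise. So my yes is a judgement that the readings leave open.

5. The forecast says no, with a top of 95%: “After that it is first order”. We part on the first answer.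

6. North gives yes, with a top of 99.7%.

    partner + catalyst + right-handed substrate → catalyst + right-handed product (k = 2.60 M⁻² min⁻¹)
    precatalyst → catalyst (k = 0.00300 min⁻¹)
    solid reagent ⇌ partner, rate k3*(cs3 - [partner]) while solid is left; crystals form when [partner] > cs3 (solubility = 0.240 M, k = 0.0110 min⁻¹)
    partner + catalyst + left-handed substrate → catalyst + left-handed product (k = 33.0 M⁻² min⁻¹)

The wanted excess stands at 30.2 h, with 33.8% of the two substrates charged together left as right-handed substrate. Between 20.0 h and 40.0 h the sorting rate in north is 0.206 h⁻¹, twice the 0.0984 h⁻¹ read early and above the 0.125 h⁻¹ wanted.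

All runs stem from a simulated flask with constants of no real substance; noise was put on by code.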